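**Retrosynthetic overview**
- C3–OH and C4–Br: equilibrating (Meerwein–Ponndorf–Verley) reduction of the α'-bromo enone, which comes from kinetic α'-bromination of the spiro enone; the enone comes from allylic oxidation of the spiro diene.
- Key disconnection, spiro bond C6–C7: the tetrasubstituted ring alkene attacks a 2-bromoallyl cation. This cation is a 2-oxyallyl (enolonium) equivalent, so an alkene carbon and the α-carbon of the masked C8 ketone, both normally nucleophilic, are joined, under a chiral counter-anion.
- Cation precursor, bond C8–C9: 1-bromovinyllithium (an acetyl-anion equivalent) adds to the methyl ketone of dihydro-β-ionone, joining two carbonyl-level carbons.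
- Ring order: ring A is bought; ring B and the spiro centre are made in one step; the vinyl bromide is carried from step 1.

Assumption: spiro[5.5]undecane numbering is used (C1–C5 ring A, C6 spiro atom, C7–C11 ring B, C7 next to the brominated alkene carbon C8), so the target is the (3S,4S,6S) isomer with OH trans to the C4 bromine and that bromine cis to C7; the C6 label reads R in 6 and 7 and S in 8–10 only because substituent priorities change, not the spatial arrangement.

**Step 1**
Reactants: 1 dihydro-β-ionone (4-(2,6,6-trimethylcyclohex-1-en-1-yl)butan-2-one); 2 vinyl bromide (bromoethene)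
Product: 4 rac-2-bromo-3-methyl-5-(2,6,6-trimethylcyclohex-1-en-1-yl)pent-1-en-3-ol, via 1-bromovinyllithium 3 (not isolated)
Conditions: 2 (1.5 equiv), LiN(iPr)2 (1.5 equiv), THF/Et2O/pentane 4:1:1, −110 °C, 20 min; then 1, −110 → −90 °C; H2O
Reagents that add atoms: none
Why: Below −105 °C LiN(iPr)2 removes the α-hydrogen of vinyl bromide to give 3, an acetyl-anion equivalent whose carbon is at the ketone oxidation level, and this adds 1,2 to the methyl ketone faster than it enolises it (organolithium carbonyl addition); the carbinol centre is racemic and is erased in step 2.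

**Step 2**
Reactants: 4
Product: 6 (R)-8-bromo-1,5,5,9-tetramethylspiro[5.5]undeca-1,8-diene, via allyl cation 5 (not isolated)
Conditions: imidodiphosphorimidate (IDPi) acid HN[P(=NSO2CF3)(O2C20H10Ar2)]2 (Ar = 3,5-(CF3)2C6H3, both binaphthyl units of the same hand, whichever leads to (R)-6; 5 mol %), 5 Å MS, (CF3)2CHOH/CHCl3 1:4, −40 → 0 °C
Reagents that add atoms: none
Why: Proposed new method: the confined strong acid ionises the tertiary 2-bromoallylic alcohol to cation 5, held as a contact ion pair in the chiral anion pocket; the ring alkene attacks the primary allyl terminus through C6 in a six-membered chair-like transition state (cation–olefin spirocyclisation), the anion choosing one enantiotopic face of C6 and so setting the spiro centre, and loss of the C2 hydrogen from the tertiary C1 cation gives the endocyclic alkene; the closest known reaction types are chiral-anion-controlled substitutions through allyl-cation ion pairs and IDPi-catalysed enantioselective cation–olefin cyclisations; the sense of induction is not predictable, so it is read from an anomalous-dispersion X-ray structure of 9 after the first run and the acid enantiomer is chosen accordingly.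

**Step 3**
Reactants: 6
Product: 7 (R)-8-bromo-1,5,5,9-tetramethylspiro[5.5]undeca-1,8-dien-3-one
Conditions: Rh2(C6H10NO)4 (dirhodium tetracaprolactamate, 1 mol %), tBuOOH (70% aq, 5 equiv), ClCH2CH2Cl, 40 °C
Reagents that add atoms: tert-butyl hydroperoxide, CC(C)(C)OO
Why: Rhodium-caprolactamate/tBuOOH allylic oxidation (H-abstraction by the tert-butylperoxyl radical, then collapse of the allylic peroxide to the ketone) should take the unhindered C3 methylene next to the trisubstituted alkene, because the allylic C–H bonds of ring B are deactivated by the vinylic bromine (C7–H is also neopentylic) and the C1 end of the allyl radical is blocked by quaternary C6; C6 is untouched.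

**Step 4**
Reactants: 7
Product: 9 (4S,6S)-4,8-dibromo-1,5,5,9-tetramethylspiro[5.5]undeca-1,8-dien-3-one, via lithium dienolate 8 (not isolated)
Conditions: LiN(iPr)2 (1.1 equiv), THF, −78 °C; then added to N-bromosuccinimide (1.05 equiv), THF, −78 °C; pH 7 buffer
Reagents that add atoms: N-bromosuccinimide, O=C1CCC(=O)N1Br
Why: Kinetic deprotonation of this isophorone-type enone takes the α'-methylene C4 (cross-conjugated dienolate 8) and enolate α-bromination puts bromine on C4; the centre is set by 1,3-induction from C6, the epimer with equatorial bromine cis to C7 (ring A half-chair with the C11 arm pseudoaxial) being expected to be favoured only modestly, so the 4-epimer is separated by chromatography and recycled through the enol.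

**Step 5**
Reactants: 9
Product: 10 (3S,4S,6S)-4,8-dibromo-1,5,5,9-tetramethylspiro[5.5]undeca-1,8-dien-3-ol
Conditions: Al(OiPr)3 (1.5 equiv), iPrOH/toluene 1:1, acetone (0.2 equiv), 60 °C, to constant ratio; aq work-up
Reagents that add atoms: none
Why: Meerwein–Ponndorf–Verley reduction is reversible (Oppenauer back-reaction through the acetone present), so the carbinol epimers equilibrate to the more stable one, with OH pseudoequatorial and trans to the equatorial C4 bromine (the cis epimer has OH syn-axial to the axial C5 methyl), which sets C3 as S; a kinetic hydride would attack anti to that methyl and give the cis epimer, and the 1,2-selective reagent leaves both C=C bonds and both C–Br bonds intact.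

**Compound list**
1 | dihydro-β-ionone, 4-(2,6,6-trimethylcyclohex-1-en-1-yl)butan-2-one | CC(=O)CCC1=C(C)CCCC1(C)C | starting material
2 | vinyl bromide (bromoethene) | C=CBr | starting material
3 | 1-bromovinyllithium (1-bromo-1-lithioethene) | [Li]C(Br)=C | intermediate
4 | rac-2-bromo-3-methyl-5-(2,6,6-trimethylcyclohex-1-en-1-yl)pent-1-en-3-ol | C=C(Br)C(C)(O)CCC1=C(C)CCCC1(C)C | intermediate
5 | 2-bromo-3-methyl-5-(2,6,6-trimethylcyclohex-1-en-1-yl)pent-1-en-3-ylium (2-bromoallyl cation, paired with the catalyst anion) | C=C(Br)[C+](C)CCC1=C(C)CCCC1(C)C | intermediate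
6 | (R)-8-bromo-1,5,5,9-tetramethylspiro[5.5]undeca-1,8-diene | CC1=CCCC(C)(C)[C@]12CCC(C)=C(Br)C2 | intermediate
7 | (R)-8-bromo-1,5,5,9-tetramethylspiro[5.5]undeca-1,8-dien-3-one | CC1=CC(=O)CC(C)(C)[C@]12CCC(C)=C(Br)C2 | intermediate
8 | lithium (6S)-8-bromo-1,5,5,9-tetramethylspiro[5.5]undeca-1,3,8-trien-3-olate | CC1=CC(O[Li])=CC(C)(C)[C@]12CCC(C)=C(Br)C2 | intermediate
9 | (4S,6S)-4,8-dibromo-1,5,5,9-tetramethylspiro[5.5]undeca-1,8-dien-3-one | CC1=CC(=O)[C@@H](Br)C(C)(C)[C@]12CCC(C)=C(Br)C2 | intermediate
10 | (3S,4S,6S)-4,8-dibromo-1,5,5,9-tetramethylspiro[5.5]undeca-1,8-dien-3-ol | CC1=C[C@H](O)[C@@H](Br)C(C)(C)[C@]12CCC(C)=C(Br)C2 | target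

**Totals**
Total step count: 5. Longest linear sequence: 5 steps (1 → 4 → 6 → 7 → 9 → 10).

**Three steps most likely to fail**

Step 2. The enantioselective ion-pair spirocyclisation is untested: the ee may be low, or the cation may give dienes or the fused five-ring mode instead. The fallback sets out from 4 and comes back at 7. Compound 4 is cyclised without stereocontrol (CF3SO3H 5 mol %, (CF3)2CHOH/CH2Cl2, −20 °C) to the racemic spiro diene F1. This is oxidised under the step 3 conditions to the racemic enone F2. F2 is resolved by preparative SFC on an amylose tris(3,5-dimethylphenylcarbamate) phase (CO2/MeOH); the (R)-enantiomer is 7 and the (S)-enone F3 is discarded.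

Step 4. Induction from C6 to C4 relies on the small difference between the two ring B methylene arms and may give a poor epimer ratio. The fallback sets out from 7 and comes back at 9. Dienolate 8 is hydroxylated with (+)-(camphorsulfonyl)oxaziridine, so that the reagent rather than the weakly biased enolate face decides the configuration (the antipodal reagent is used if the sense is wrong); this gives the (4R,6S)-4-hydroxy enone F4. (CF3SO2)2O/2,6-lutidine converts it into the triflate F5. Bu4NBr in acetone then displaces the triflate with inversion to give 9; the SN2 step is activated by the adjacent carbonyl, has no elimination pathway because C5 bears no hydrogen, but is slowed by the neopentyl position.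

Step 5. The equilibrium may not favour the trans isomer enough, or the α-bromo ketone/bromohydrin may degrade or epimerise at C4 under the aluminium alkoxide. The fallback sets out from 9 and comes back at 10. Kinetic reduction with LiBH(sec-Bu)3 (THF, −78 °C; attack anti to the axial C5 methyl) gives the cis-bromohydrin F6. Mitsunobu inversion (4-nitrobenzoic acid, PPh3, DIAD, THF, 0 °C) gives the (3S) 4-nitrobenzoate F7. Brief K2CO3/MeOH at 0 °C, kept short to avoid epoxide closure, releases 10.

**Further compounds**
F1 | step 2 | racemic 8-bromo-1,5,5,9-tetramethylspiro[5.5]undeca-1,8-diene | CC1=CCCC(C)(C)C12CCC(C)=C(Br)C2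
F2 | step 2 | racemic 8-bromo-1,5,5,9-tetramethylspiro[5.5]undeca-1,8-dien-3-one | CC1=CC(=O)CC(C)(C)C12CCC(C)=C(Br)C2
F3 | step 2 | (S)-8-bromo-1,5,5,9-tetramethylspiro[5.5]undeca-1,8-dien-3-one | CC1=CC(=O)CC(C)(C)[C@@]12CCC(C)=C(Br)C2
F4 | step 4 | (4R,6S)-8-bromo-4-hydroxy-1,5,5,9-tetramethylspiro[5.5]undeca-1,8-dien-3-one | CC1=CC(=O)[C@H](O)C(C)(C)[C@]12CCC(C)=C(Br)C2
F5 | step 4 | (4R,6S)-8-bromo-1,5,5,9-tetramethyl-3-oxospiro[5.5]undeca-1,8-dien-4-yl trifluoromethanesulfonate | CC1=CC(=O)[C@H](OS(=O)(=O)C(F)(F)F)C(C)(C)[C@]12CCC(C)=C(Br)C2
F6 | step 5 | (3R,4S,6S)-4,8-dibromo-1,5,5,9-tetramethylspiro[5.5]undeca-1,8-dien-3-ol | CC1=C[C@@H](O)[C@@H](Br)C(C)(C)[C@]12CCC(C)=C(Br)C2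
F7 | step 5 | (3S,4S,6S)-4,8-dibromo-1,5,5,9-tetramethylspiro[5.5]undeca-1,8-dien-3-yl 4-nitrobenzoate | CC1=C[C@H](OC(=O)c3ccc(cc3)[N+](=O)[O-])[C@@H](Br)C(C)(C)[C@]12CCC(C)=C(Br)C2
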